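In each half of the target the 4-hydroxyphenyl ring B is bonded to C3 of pyranone ring C, while C2 is a bare CH next to O1: the pattern left by a 1,2-aryl shift. Both C3–C1' bonds are therefore made at once by a twofold oxidative rearrangement of a biaryl bischalcone, in which the anisyl rings sit on the future C2 carbons; each C2 emerges as a dimethyl acetal ready to close onto O1. The precursor is a racemic 3,3'-bis(4-methoxycinnamoyl)biphenyl carrying benzyl ethers on the two oxygens destined to become O1 and methyl ethers elsewhere; its C8–C8' axis comes from an Ullmann coupling.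

Key step: step 5

Assumption: the target SMILES defines no configuration at the hindered C8–C8' axis and the molecule has no stereocentre, so the racemate is the goal and no step has to control stereochemistry.

Remark on the biaryl bond: it is made by copper coupling of an aryl iodide and not by oxidising 3,4,5-trimethoxyphenol, because 4-methoxyphenols of that type are prone to oxidative demethylation to 2,6-dimethoxy-para-benzoquinone.

Remark on the benzyl ether: of the two oxygens ortho to each acyl group, only the one also flanked by the biaryl carbon is benzylated. This fixes which oxygen becomes O1 and hence the 8,8' (not 6,6') linkage.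

Remark on supply: compound 1 is a catalogue chemical; if needed it is available in one step from 3,4,5-trimethoxyphenol with AcOH/BF3·OEt2.

Step 1
Reactants: 1 1-(6-hydroxy-2,3,4-trimethoxyphenyl)ethan-1-one
Product: 2 1-(2-hydroxy-3-iodo-4,5,6-trimethoxyphenyl)ethan-1-one
Conditions: NIS (1.05 equiv), TFA (cat.), MeCN, rt
Reagents that add atoms: N-iodosuccinimide, O=C1CCC(=O)N1I
Why: Electrophilic aromatic iodination can occur only at the single unsubstituted ring carbon, which is activated by the ortho hydroxyl and the ortho and para methoxy groups, so one regioisomer should form.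

Step 2
Reactants: 2 1-(2-hydroxy-3-iodo-4,5,6-trimethoxyphenyl)ethan-1-one; 3 benzyl bromide
Product: 4 1-[2-(benzyloxy)-3-iodo-4,5,6-trimethoxyphenyl]ethan-1-one
Conditions: BnBr, K2CO3, DMF, 60 °C
Reagents that add atoms: none
Why: Williamson ether synthesis on the hydrogen-bonded phenol in warm DMF should cap the oxygen that later becomes O1 and keep it from interfering in the coupling and in the oxidative rearrangement.

Step 3
Reactants: 4 1-[2-(benzyloxy)-3-iodo-4,5,6-trimethoxyphenyl]ethan-1-one (two molecules)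
Product: 5 1,1'-[2,2'-bis(benzyloxy)-4,4',5,5',6,6'-hexamethoxy[1,1'-biphenyl]-3,3'-diyl]di(ethan-1-one), racemic about the biaryl axis
Conditions: activated Cu powder (5 equiv), DMF, 150 °C, Ar
Reagents that add atoms: none
Why: Ullmann reductive homocoupling of di-ortho-alkoxy iodoacetophenones is an established way to tetra-ortho-oxygenated biaryls, and the only new stereogenic element, the axis, forms without control as the racemate.

Step 4
Reactants: 5 1,1'-[2,2'-bis(benzyloxy)-4,4',5,5',6,6'-hexamethoxy[1,1'-biphenyl]-3,3'-diyl]di(ethan-1-one); 6 4-methoxybenzaldehyde (2.5 equiv)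
Product: 7 (2E,2'E)-1,1'-[2,2'-bis(benzyloxy)-4,4',5,5',6,6'-hexamethoxy[1,1'-biphenyl]-3,3'-diyl]bis[3-(4-methoxyphenyl)prop-2-en-1-one]
Conditions: KOH, EtOH, rt
Reagents that add atoms: none
Why: Twofold Claisen–Schmidt condensation of the methyl ketones with a non-enolisable aldehyde should give the (E,E)-bis-enone by E1cB dehydration under thermodynamic control, and the benzyl cap rules out flavanone closure.

Step 5
Reactants: 7 (2E,2'E)-1,1'-[2,2'-bis(benzyloxy)-4,4',5,5',6,6'-hexamethoxy[1,1'-biphenyl]-3,3'-diyl]bis[3-(4-methoxyphenyl)prop-2-en-1-one]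
Product: 8 1,1'-[2,2'-bis(benzyloxy)-4,4',5,5',6,6'-hexamethoxy[1,1'-biphenyl]-3,3'-diyl]bis[3,3-dimethoxy-2-(4-methoxyphenyl)propan-1-one], mixture of diastereomers
Conditions: Tl(NO3)3·3H2O (2.4 equiv), MeOH–HC(OMe)3 (1:1), rt
Reagents that add atoms: methanol, CO
Why: Oxythallation places thallium on Cα and methanol on the benzylic Cβ of each enone. The 4-methoxyphenyl ring then shifts from Cβ to Cα through a phenonium ion while monovalent thallium leaves, and the methoxy-stabilised cation left at Cβ is captured by methanol as the dimethyl acetal. The closest known reaction is the Tl(NO3)3-mediated oxidative rearrangement of 2'-alkoxychalcones to 1,2-diaryl-3,3-dimethoxypropan-1-ones, here run on both enones of one molecule. No ring is closed. The two new CH(aryl) centres lie α to a ketone, are not controlled (a diastereomer mixture across the racemic axis is expected) and vanish when C2=C3 forms in step 6. The step needs aryl rather than aroyl migration and rearrangement rather than plain dimethoxylation or aurone/flavone closure: the electron-releasing 4-methoxy group secures the first, the benzyl cap on O2 the second, and the fully substituted, ketone-deactivated ring A offers no CH for ring thallation.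

Step 6
Reactants: 8 1,1'-[2,2'-bis(benzyloxy)-4,4',5,5',6,6'-hexamethoxy[1,1'-biphenyl]-3,3'-diyl]bis[3,3-dimethoxy-2-(4-methoxyphenyl)propan-1-one]
Product: 11 5,5',6,6',7,7'-hexamethoxy-3,3'-bis(4-methoxyphenyl)-4H,4'H-[8,8'-bichromene]-4,4'-dione, via bis-phenol keto acetal 9 (not isolated), via bis(2-methoxyisoflavanone) 10 (not isolated)
Conditions: H2 (1 atm), 10% Pd/C, MeOH–EtOAc, rt; filter; then conc. HCl, MeOH, 60 °C
Reagents that add atoms: none
Why: Catalytic hydrogenolysis frees the two phenols, which under acid add to the oxocarbenium ions from the acetals (6-exo-trig transacetalisation) and then lose methanol by β-elimination to give the conjugated pyranones, erasing the two CH stereocentres.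

Step 7
Reactants: 11 5,5',6,6',7,7'-hexamethoxy-3,3'-bis(4-methoxyphenyl)-4H,4'H-[8,8'-bichromene]-4,4'-dione
Product: 12 5,5',6,6',7,7'-hexahydroxy-3,3'-bis(4-hydroxyphenyl)-4H,4'H-[8,8'-bichromene]-4,4'-dione, racemic about the C8–C8' axis
Conditions: BBr3 (excess), CH2Cl2, −78 °C to rt, Ar; then MeOH, H2O
Reagents that add atoms: none
Why: Lewis-acid ether cleavage with BBr3 should remove all eight aryl methyl ethers under aprotic, low-temperature conditions that do not open the pyranone, so no Wessely–Moser-type shift of the biaryl bond from C8 to C6 is expected.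

Compound list
1 | 1-(6-hydroxy-2,3,4-trimethoxyphenyl)ethan-1-one | CC(=O)c1c(O)cc(OC)c(OC)c1OC | starting material
2 | 1-(2-hydroxy-3-iodo-4,5,6-trimethoxyphenyl)ethan-1-one | CC(=O)c1c(O)c(I)c(OC)c(OC)c1OC | intermediate
3 | benzyl bromide | BrCc1ccccc1 | starting material
4 | 1-[2-(benzyloxy)-3-iodo-4,5,6-trimethoxyphenyl]ethan-1-one | CC(=O)c1c(OCc2ccccc2)c(I)c(OC)c(OC)c1OC | intermediate
5 | 1,1'-[2,2'-bis(benzyloxy)-4,4',5,5',6,6'-hexamethoxy[1,1'-biphenyl]-3,3'-diyl]di(ethan-1-one), racemic axis | CC(=O)c1c(OCc2ccccc2)c(-c2c(OCc3ccccc3)c(C(C)=O)c(OC)c(OC)c2OC)c(OC)c(OC)c1OC | intermediate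
6 | 4-methoxybenzaldehyde | COc1ccc(C=O)cc1 | starting material
7 | (2E,2'E)-1,1'-[2,2'-bis(benzyloxy)-4,4',5,5',6,6'-hexamethoxy[1,1'-biphenyl]-3,3'-diyl]bis[3-(4-methoxyphenyl)prop-2-en-1-one] | COc1ccc(/C=C/C(=O)c2c(OCc3ccccc3)c(-c3c(OCc4ccccc4)c(C(=O)/C=C/c4ccc(OC)cc4)c(OC)c(OC)c3OC)c(OC)c(OC)c2OC)cc1 | intermediate
8 | 1,1'-[2,2'-bis(benzyloxy)-4,4',5,5',6,6'-hexamethoxy[1,1'-biphenyl]-3,3'-diyl]bis[3,3-dimethoxy-2-(4-methoxyphenyl)propan-1-one], diastereomer mixture | COc1ccc(C(C(OC)OC)C(=O)c2c(OCc3ccccc3)c(-c3c(OCc4ccccc4)c(C(=O)C(C(OC)OC)c4ccc(OC)cc4)c(OC)c(OC)c3OC)c(OC)c(OC)c2OC)cc1 | intermediate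
9 | 1,1'-[2,2'-dihydroxy-4,4',5,5',6,6'-hexamethoxy[1,1'-biphenyl]-3,3'-diyl]bis[3,3-dimethoxy-2-(4-methoxyphenyl)propan-1-one], diastereomer mixture | COc1ccc(C(C(OC)OC)C(=O)c2c(O)c(-c3c(O)c(C(=O)C(C(OC)OC)c4ccc(OC)cc4)c(OC)c(OC)c3OC)c(OC)c(OC)c2OC)cc1 | intermediate
10 | 2,2',5,5',6,6',7,7'-octamethoxy-3,3'-bis(4-methoxyphenyl)-2,2',3,3'-tetrahydro-4H,4'H-[8,8'-bichromene]-4,4'-dione, diastereomer mixture | COC1Oc2c(-c3c(OC)c(OC)c(OC)c4c3OC(OC)C(c3ccc(OC)cc3)C4=O)c(OC)c(OC)c(OC)c2C(=O)C1c1ccc(OC)cc1 | intermediate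
11 | 5,5',6,6',7,7'-hexamethoxy-3,3'-bis(4-methoxyphenyl)-4H,4'H-[8,8'-bichromene]-4,4'-dione | COc1ccc(-c2coc3c(-c4c(OC)c(OC)c(OC)c5c(=O)c(-c6ccc(OC)cc6)coc45)c(OC)c(OC)c(OC)c3c2=O)cc1 | intermediate
12 | 5,5',6,6',7,7'-hexahydroxy-3,3'-bis(4-hydroxyphenyl)-4H,4'H-[8,8'-bichromene]-4,4'-dione | O=c1c(-c2ccc(O)cc2)coc2c(-c3c(O)c(O)c(O)c4c(=O)c(-c5ccc(O)cc5)coc34)c(O)c(O)c(O)c12 | target

Total step count: 7. Longest linear sequence: 7 steps (1 to 12).

Steps most likely to fail

Step 5. The rearrangement may stop after one enone, one arm may only take up two methoxy groups without aryl migration, or the electron-rich rings may be over-oxidised. A same-disconnection variant is PhI(OH)OTs in MeOH–HC(OMe)3. The fallback that changes the approach makes the C3–C1' bonds by cross-coupling instead. It sets out from 5: hydrogenolysis (H2, Pd/C, EtOAc) should give 1,1'-[2,2'-dihydroxy-4,4',5,5',6,6'-hexamethoxy[1,1'-biphenyl]-3,3'-diyl]di(ethan-1-one) F1. Heating with N,N-dimethylformamide dimethyl acetal should give the bis-enaminone F2. Iodine in MeOH should close both rings to 3,3'-diiodo-5,5',6,6',7,7'-hexamethoxy-4H,4'H-[8,8'-bichromene]-4,4'-dione F3. Twofold Suzuki–Miyaura coupling with 4-methoxyphenylboronic acid (Pd(PPh3)4, K2CO3, DME–H2O, 80 °C) then rejoins the route at 11.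

Step 3. Protodeiodination may compete and the coupling may stall, because the new bond is flanked by four ortho oxygen substituents; benzyl loss at high temperature is also possible. The fallback sets out from 4. Miyaura borylation of one portion (B2pin2, PdCl2(dppf), KOAc, dioxane, 90 °C) should give 1-[2-(benzyloxy)-4,5,6-trimethoxy-3-(4,4,5,5-tetramethyl-1,3,2-dioxaborolan-2-yl)phenyl]ethan-1-one F4. Suzuki–Miyaura coupling of F4 with a second portion of 4 (Pd(OAc)2, SPhos, K3PO4, toluene–H2O, 100 °C), a catalyst system suited to tetra-ortho-substituted biaryls, rejoins the route at 5.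

Step 7. Cleavage of the eight ethers may be incomplete (the flanked 6-methoxy groups last), and the pyrogallol-type rings may oxidise in air during isolation of the free polyphenol. The fallback sets out from 11 and adds a protect–purify–release relay. The crude product of BBr3 cleavage is acetylated without isolation (Ac2O, pyridine) to the octaacetate F5, which is stable on silica and separable from partly methylated material. Acid methanolysis (HCl, degassed MeOH) then returns to 12.

Further compounds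
F1 | step 5 | 1,1'-[2,2'-dihydroxy-4,4',5,5',6,6'-hexamethoxy[1,1'-biphenyl]-3,3'-diyl]di(ethan-1-one) | CC(=O)c1c(O)c(-c2c(O)c(C(C)=O)c(OC)c(OC)c2OC)c(OC)c(OC)c1OC
F2 | step 5 | (2E,2'E)-1,1'-[2,2'-dihydroxy-4,4',5,5',6,6'-hexamethoxy[1,1'-biphenyl]-3,3'-diyl]bis[3-(dimethylamino)prop-2-en-1-one] | CN(C)/C=C/C(=O)c1c(O)c(-c2c(O)c(C(=O)/C=C/N(C)C)c(OC)c(OC)c2OC)c(OC)c(OC)c1OC
F3 | step 5 | 3,3'-diiodo-5,5',6,6',7,7'-hexamethoxy-4H,4'H-[8,8'-bichromene]-4,4'-dione | O=c1c(I)coc2c(-c3c(OC)c(OC)c(OC)c4c(=O)c(I)coc34)c(OC)c(OC)c(OC)c12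
F4 | step 3 | 1-[2-(benzyloxy)-4,5,6-trimethoxy-3-(4,4,5,5-tetramethyl-1,3,2-dioxaborolan-2-yl)phenyl]ethan-1-one | CC(=O)c1c(OCc2ccccc2)c(B2OC(C)(C)C(C)(C)O2)c(OC)c(OC)c1OC
F5 | step 7 | 5,5',6,6',7,7'-hexaacetoxy-3,3'-bis(4-acetoxyphenyl)-4H,4'H-[8,8'-bichromene]-4,4'-dione | CC(=O)Oc1ccc(-c2coc3c(-c4c(OC(C)=O)c(OC(C)=O)c(OC(C)=O)c5c(=O)c(-c6ccc(OC(C)=O)cc6)coc45)c(OC(C)=O)c(OC(C)=O)c(OC(C)=O)c3c2=O)cc1
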